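## Structural features

Glyinflanin D is an achiral dibenzoylmethane: a propane-1,3-dione chain whose two carbonyl carbons are each bonded to C6 of a 2,2-dimethyl-2H-chromene. Ring A carries nothing else, whereas ring B carries a hydroxyl on C7, ortho to the acyl group and hydrogen-bonded to it. There are no stereocentres, so no stereochemical relationships have to be set; the two C3=C4 alkenes are cis by virtue of the pyran rings. The fragile parts are the two 2H-chromenes (styrene-like alkenes open to acid-catalysed hydration and dimerisation) and the ortho-hydroxyaryl 1,3-diketone, which cyclodehydrates to a 2-arylchromone in acid and can undergo retro-Claisen cleavage in hot aqueous base. The real difficulty is regiochemical and lies in ring B: the pyran must be fused linearly to a resorcinol-type ring, with O1 para and the hydroxyl ortho to the acyl group, whereas pyran annulation of 2,4-dioxygenated aryl ketones tends to go to the carbon between the two oxygens and give the angular isomer. Ring A has no such problem, because a para-acylphenol has two equivalent ortho positions. The key step exploits the substitution pattern of the carbocycle of ring B: oxygen on C7 and C8a, hydrogen on C8 between them, the acyl group on C6, and C4a bonded to C4. That is exactly the pattern a 1,1,3-trioxygenated diene imprints on an alkynone, so the benzene ring can be built with O1, C2, C3 and C4 already in place.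

## Logic of the disconnections

18 is cut at the bond between the central methylene and the carbonyl that carries ring A, giving 13 and 17. This is the crossed Claisen pairing of an ortho-hydroxyaryl methyl ketone with a non-enolisable aryl ester, so the diketone is formed last and only one enolate is possible. The two halves are of similar size and neither contains the sensitive diketone. The forward step must be basic throughout and end with a buffered quench, since base is tolerated by both chromenes and acid is not.

13 is taken back to 12 by removing the C3=C4 unsaturation of ring B; no skeletal bond is cut. The saturated pyran ring is the form that can be carried through enolate chemistry and a cycloaddition. The demand on the forward step is a dehydrogenation confined to C3 and C4; it is helped by the C7 oxygen (para to C4a) and by O1, which stabilise positive charge at benzylic C4, and by the quaternary C2, which blocks further oxidation.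

12 is cut at C4a–C5 and C6–C7, giving 9 and 10. This removes the whole benzene ring of ring B and leaves O1 and C4 attached to the four-carbon component, so linear fusion is decided before the arene exists. The forward step must deliver one orientation of the alkynone and then aromatise with retention of exactly one oxygen on C7.

9 is cut at its O–Si bond, back to 7 by way of dienolate 8. The only enolisable position of 7 is ring C3, γ to the ester, so the demand is kinetic γ-deprotonation and trapping on oxygen, followed by handling without water. The trimethylsilyl methyl ketene acetal is retained because it is the form whose cycloaddition behaviour is established; the improvement lies in using it crude, without chromatography.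

7 is cut at its exocyclic C=C bond, leading through 6 to 3 and 4 (as its enolate 5); the bond broken is the one between ring C2 and the acetate carbon. The forward steps must stop at single addition to the lactone and then dehydrate toward the conjugated exocyclic position without ionising the tertiary C–O bond.

3 is cut at one C–CH3 bond and at the lactone C–O bond, back to 1. The demand is addition of one methyl nucleophile to the ketone in the presence of the ester, after which lactonisation is favoured by the gem-dimethyl group.

17 is cut at C4–C4a and O1–C2 of ring A, back to 15, and 15 at its ether O–C bond, back to 14. Both ortho positions of 14 are equivalent, so the propargyl Claisen cascade (through 16) has no regiochemical question; it only requires heat and a non-acidic medium.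

## Other disconnections considered

Alternative 1: The cut removes all four methyl groups. The four C2–CH3 bonds are disconnected, which turns each chromene into a coumarin, so the diketone would be assembled as bis-coumarin A2 with the ring B hydroxyl masked as a methoxymethyl ether. In the forward key step the first equivalents of a methyl Grignard reagent convert A2 into its magnesium diketonate, and the excess adds twice to each lactone carbonyl, opening both lactones to the bis(Z-allylic tertiary alcohol) A1. Mild acid would then have to close both pyran rings and remove the acetal.
- In its favour: coumarins are robust and tolerate conditions that threaten 2H-chromenes, so the sensitive rings would appear only at the end. The Z geometry needed for ring closure is inherited from the lactones, and no dehydrogenation is needed. On late unveiling of the fragile rings and on the absence of an oxidation step it is the better plan.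
- Against it here: one reagent must discriminate between lactone carbonyls and a diketonate protected only by charge and chelation, with a large excess of Grignard reagent acting on a polyanion of doubtful solubility. Conjugate addition at C4 of the coumarins can compete. The closing acid step meets the ortho-hydroxy diketone just as the acetal is lost, which is the situation in which cyclodehydration to a chromone is expected.
- Comparison: structurally the ring B question is moved, not removed, because a 6-acyl-7-oxygenated coumarin raises the same linear-versus-angular issue in its own preparation; the chosen plan settles it by construction in step 5. Mechanistically this plan relies on relative carbonyl reactivity, the chosen one on orbital-controlled regiochemistry. In step count (two coumarin halves, protection, condensation, key step, ring closure, deprotection) it is expected to be at best equal and probably longer.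

Alternative 2: Both pyran rings are cut at once, at C4–C4a and O1–C2, leading to the bis(1,1-dimethylpropargyl) ether A4 of a preformed diketone in which C8 of the future ring B carries iodine. Forward, heating A4 sets off two aromatic propargyl Claisen rearrangements. Each forms C4a–C4 by [3,3] shift and, after enolisation and a 1,5-hydrogen shift, closes O1–C2 by oxa-6π electrocyclisation to give A3, from which the iodine must then be removed reductively.
- In its favour: the chemistry is that of step 8 of the chosen route, so for ring A it is equally well founded. Both heterocycles arise in one operation, and the alkyne delivers the chromene oxidation level directly, so no dehydrogenation is needed (better on that point). The sequence could be one or two steps shorter.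
- Against it here: ring B regiochemistry is enforced by a blocking group that costs an installation and a removal. The tertiary propargyl ether must be made at a phenol flanked by iodine. An aryl iodide and an enolised diketone must survive temperatures near 200 °C, and rearrangement toward the iodinated carbon with loss or migration of iodine cannot be excluded. The final deiodination must spare two styrene-type alkenes and the diketone.
- Comparison: on structure, fixing linear fusion by having O1 and C4 on the diene is more secure than blocking. On mechanism both plans are pericyclic and create no stereochemistry, so they are equal. On step economy the alternative is equal or slightly better if every step holds, but it takes the diketone through its harshest step, whereas the chosen plan forms the diketone last.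

Alternative 3: The benzene ring of ring A is cut at C4a–C5 and C6–C7, leading to the pyran-fused 2-pyranone A6 and methyl propiolate A7. Forward, A7 adds across C3 and C6 of the pyranone ring of A6, the bridged adduct loses its carboxyl bridge as gas by retro-[4+2], and the benzoate A5 results; A5 is the same compound as 17.
- In its favour: it is the conceptual twin of the chosen key step and its equal in reaction type and polarity-based regiocontrol. The pyranone carbon next to the alkoxy-bearing carbon is the nucleophilic terminus and should bond to the unsubstituted alkyne carbon, placing the ester para to the pyran oxygen. The pyran alkene is present from the start, so no dehydrogenation is needed (better on that point), and aromatisation is irreversible.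
- Against it here: it spends a cycloaddition on the ring that poses no problem, since 17 should be reachable from 14 in two conventional steps. A6 would have to come from a hydroxypyranone lacking the customary 6-methyl group, a less accessible building block. Pyranone–alkyne cycloadditions usually need high temperatures, at which the 2H-pyran of A6 can open electrocyclically. The ring B difficulty is left untouched.
- Comparison: structurally the chosen plan aims its ring-forming step at the difficult ring and this one at the easy ring. Mechanistically the two are equal. In step economy nothing is saved for ring A and ring B still needs its own solution, so overall it is inferior.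

Key step: step 5

Remark on the chemistry: 6 is written as the cyclic hemiketal although it may equilibrate with its open-chain hydroxy keto ester, and the ketene acetal geometry of 8 and 9 is written as E and Z, respectively (expected from carbonyl-directed γ-deprotonation of E-configured 7); neither point affects the outcome, since step 3 funnels both forms of 6 to 7 and the geometry of 9 disappears on aromatisation.

## Steps

Step 1
Reactants: 1 ethyl 5-oxohexanoate
Product: 3 6,6-dimethyloxan-2-one, via ethyl 5-hydroxy-5-methylhexanoate 2 (not isolated)
Conditions: MeMgBr (1.05 equiv), THF, −78 → 0 °C; then 1 M HCl, rt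
Reagents that add atoms: methylmagnesium bromide, C[Mg]Br
Why: Grignard addition to the ketone is much faster than to the ester at low temperature, and the tertiary alkoxide (or alcohol 2 during the acidic work-up) closes the six-membered lactone with loss of ethanol, helped by the gem-dimethyl (Thorpe–Ingold) effect; no stereocentre is formed.

Step 2
Reactants: 3 6,6-dimethyloxan-2-one; 4 methyl acetate
Product: 6 methyl 2-(2-hydroxy-6,6-dimethyloxan-2-yl)acetate (racemic hemiketal), via lithium enolate of methyl acetate 5 (not isolated)
Conditions: LiN(iPr)2 (2.2 equiv), 4 (2.2 equiv), THF, −78 °C; then 3, −78 → −40 °C; AcOH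
Reagents that add atoms: none
Why: Claisen-type addition of an ester enolate to a lactone carbonyl; the tetrahedral lithium alkoxide, or the keto ester enolate formed if it opens (hence the second equivalent of 5), resists a second addition, and protonation gives hemiketal 6, whose single stereocentre is racemic and is removed in step 3.

Step 3
Reactants: 6 methyl 2-(2-hydroxy-6,6-dimethyloxan-2-yl)acetate
Product: 7 methyl (2E)-2-(6,6-dimethyloxan-2-ylidene)acetate
Conditions: PPTS (cat.), 4 Å MS, PhMe, 80 °C
Reagents that add atoms: none
Why: Acid-catalysed dehydration of a β-hydroxy ester of hemiketal type through the cyclic oxocarbenium ion, with loss of the acidic α-proton, gives the conjugated exocyclic vinylogous carbonate; reversible protonation lets the alkene settle to the E isomer (ester trans to the ring oxygen), and the weak acid is chosen so that the tertiary C–O bond is not ionised.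

Step 4
Reactants: 7 methyl (2E)-2-(6,6-dimethyloxan-2-ylidene)acetate
Product: 9 (Z)-[2-(6,6-dimethyl-5,6-dihydro-4H-pyran-2-yl)-1-methoxyethenyloxy]trimethylsilane, via lithium dienolate 8 (not isolated)
Conditions: LiN(iPr)2 (1.1 equiv), THF, −78 °C; Me3SiCl (1.3 equiv), −78 °C → rt; pentane, filtration under Ar, no aqueous work-up, used crude
Reagents that add atoms: chlorotrimethylsilane, C[Si](C)(C)Cl
Why: Kinetic γ-deprotonation of a β-alkoxy enoate (ring C3 is the only enolisable position and lies syn to the ester) gives extended dienolate 8, which silicon traps on oxygen; this is the operation that converts 3-alkoxycrotonates into 1,1,3-trioxygenated dienes, and no stereocentre is formed.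

Step 5
Reactants: 9 (Z)-[2-(6,6-dimethyl-5,6-dihydro-4H-pyran-2-yl)-1-methoxyethenyloxy]trimethylsilane; 10 but-3-yn-2-one
Product: 12 1-(7-hydroxy-2,2-dimethyl-3,4-dihydro-2H-chromen-6-yl)ethanone, via cycloadduct 11 (not isolated)
Conditions: 10 (1.3 equiv), PhMe, 0 °C → rt; then 1 M HCl, THF, rt
Reagents that add atoms: none
Why: The electron-rich diene and the alkynone combine in a normal-demand, strongly asynchronous Diels–Alder reaction, at the limit a vinylogous Mukaiyama–Michael addition followed by closure of the allenolate onto the silyloxy(methoxy)-stabilised cation. The closest known reaction type is the cycloaddition of 1,1,3-trioxygenated vinylketene acetal dienes with alkynones, which gives acylresorcinol derivatives after aromatisation; here the 3-oxygen and the 4-carbon of the diene are tied together in the dihydropyran. The carbocycle of ring B is the one ring closed, by a two-bond intermolecular [4+2] union (C4a–C5 and C6–C7) across the s-cis diene, whose inside position at the pyran terminus carries only hydrogen. Regiochemistry is the only selectivity needed: the largest HOMO coefficient lies on the pyran carbon that becomes C4a (vinylogous to the ketene acetal and β to the ring enol-ether oxygen), so it bonds to the unsubstituted β-carbon of the ynone while the ketene acetal carbon bonds to the acyl-bearing carbon, placing the acetyl group on C6 next to the C7 oxygen. Linear fusion needs no control because O1 and C4 are already attached to the diene. Adduct 11 has two stereocentres (C4a and C7) of no consequence; in dilute acid the mixed ketal at C7 collapses with loss of methanol and the silyl group, and the shift of the C4a hydrogen to oxygen completes aromatisation to the chelated phenol. No stereocentre remains in 12.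

Step 6
Reactants: 12 1-(7-hydroxy-2,2-dimethyl-3,4-dihydro-2H-chromen-6-yl)ethanone
Product: 13 1-(7-hydroxy-2,2-dimethyl-2H-chromen-6-yl)ethanone
Conditions: DDQ (1.2 equiv), 1,4-dioxane, reflux
Reagents that add atoms: none
Why: DDQ dehydrogenation of a 2,2-dimethylchroman: hydride abstraction from benzylic C4 gives a cation stabilised by the C7 oxygen (para to C4a) and by O1, and loss of a C3 proton gives the chromene; the quaternary C2 prevents further oxidation, and the chelated phenol and the acetyl group should be spared.

Step 7
Reactants: 14 methyl 4-hydroxybenzoate
Product: 15 methyl 4-[(2-methylbut-3-yn-2-yl)oxy]benzoate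
Conditions: 3-chloro-3-methylbut-1-yne (1.5 equiv), K2CO3, KI (cat.), CuI (cat.), acetone, reflux
Reagents that add atoms: 3-chloro-3-methylbut-1-yne, CC(C)(Cl)C#C
Why: Copper-assisted O-alkylation of a phenoxide with a tertiary propargylic chloride, the standard entry to aryl 1,1-dimethylpropargyl ethers; the ester is inert under these conditions.

Step 8
Reactants: 15 methyl 4-[(2-methylbut-3-yn-2-yl)oxy]benzoate
Product: 17 methyl 2,2-dimethyl-2H-chromene-6-carboxylate, via allenylphenol 16 (not isolated)
Conditions: PhNEt2, 190 °C
Reagents that add atoms: none
Why: Aromatic propargyl Claisen rearrangement: a [3,3] shift to one of the two equivalent ortho positions and enolisation give allenylphenol 16, and a 1,5-hydrogen shift followed by oxa-6π electrocyclisation closes the 2,2-dimethyl-2H-pyran; the basic solvent suppresses acid-catalysed side reactions of the chromene.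

Step 9
Reactants: 13 1-(7-hydroxy-2,2-dimethyl-2H-chromen-6-yl)ethanone; 17 methyl 2,2-dimethyl-2H-chromene-6-carboxylate
Product: 18 Glyinflanin D [1-(2,2-dimethyl-2H-chromen-6-yl)-3-(7-hydroxy-2,2-dimethyl-2H-chromen-6-yl)propane-1,3-dione]
Conditions: NaH (4 equiv), THF, reflux; then AcOH, 0 °C
Reagents that add atoms: none
Why: Crossed Claisen condensation: the sodium phenoxide–enolate dianion of 13 attacks the non-enolisable ester 17, and deprotonation of the product to its diketonate drives the equilibrium; both chromenes are stable to base, and the buffered quench avoids acid-induced cyclodehydration to a chromone.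

## Compound list

1 | ethyl 5-oxohexanoate | CCOC(=O)CCCC(C)=O | starting material
2 | ethyl 5-hydroxy-5-methylhexanoate (formed as its bromomagnesium alkoxide) | CCOC(=O)CCCC(C)(C)O | intermediate (not isolated)
3 | 6,6-dimethyloxan-2-one (6,6-dimethyltetrahydro-2H-pyran-2-one) | CC1(C)CCCC(=O)O1 | intermediate
4 | methyl acetate | COC(C)=O | starting material
5 | lithium 1-methoxyethenolate (lithium enolate of methyl acetate) | [Li+].[O-]C(=C)OC | intermediate (not isolated)
6 | methyl 2-(2-hydroxy-6,6-dimethyloxan-2-yl)acetate (racemic) | COC(=O)CC1(O)CCCC(C)(C)O1 | intermediate
7 | methyl (2E)-2-(6,6-dimethyloxan-2-ylidene)acetate | COC(=O)/C=C1\CCCC(C)(C)O1 | intermediate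
8 | lithium dienolate of 7 (lithium (E)-2-(6,6-dimethyl-5,6-dihydro-4H-pyran-2-yl)-1-methoxyethenolate) | [Li+].CO/C([O-])=C/C1=CCCC(C)(C)O1 | intermediate (not isolated)
9 | (Z)-[2-(6,6-dimethyl-5,6-dihydro-4H-pyran-2-yl)-1-methoxyethenyloxy]trimethylsilane | CO/C(O[Si](C)(C)C)=C/C1=CCCC(C)(C)O1 | intermediate
10 | but-3-yn-2-one | CC(=O)C#C | starting material
11 | 1-[7-methoxy-2,2-dimethyl-7-(trimethylsilyloxy)-3,4,4a,7-tetrahydro-2H-chromen-6-yl]ethanone (mixture of diastereomers, racemic) | CC(=O)C1=CC2CCC(C)(C)OC2=CC1(OC)O[Si](C)(C)C | intermediate (not isolated)
12 | 1-(7-hydroxy-2,2-dimethyl-3,4-dihydro-2H-chromen-6-yl)ethanone | CC(=O)c1cc2CCC(C)(C)Oc2cc1O | intermediate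
13 | 1-(7-hydroxy-2,2-dimethyl-2H-chromen-6-yl)ethanone | CC(=O)c1cc2C=CC(C)(C)Oc2cc1O | intermediate
14 | methyl 4-hydroxybenzoate | COC(=O)c1ccc(O)cc1 | starting material
15 | methyl 4-[(2-methylbut-3-yn-2-yl)oxy]benzoate | COC(=O)c1ccc(OC(C)(C)C#C)cc1 | intermediate
16 | methyl 4-hydroxy-3-(3-methylbuta-1,2-dien-1-yl)benzoate | COC(=O)c1ccc(O)c(C=C=C(C)C)c1 | intermediate (not isolated)
17 | methyl 2,2-dimethyl-2H-chromene-6-carboxylate | COC(=O)c1ccc2OC(C)(C)C=Cc2c1 | intermediate
18 | Glyinflanin D, 1-(2,2-dimethyl-2H-chromen-6-yl)-3-(7-hydroxy-2,2-dimethyl-2H-chromen-6-yl)propane-1,3-dione | CC1(C)C=Cc2cc(C(=O)CC(=O)c3cc4c(cc3O)OC(C)(C)C=C4)ccc2O1 | target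

## Step count and least certain steps

Total step count: 9. Longest linear sequence: 7 steps (steps 1, 2, 3, 4, 5, 6 and 9); the ring A branch (steps 7 and 8) joins at step 9.

**Step 5 (key step).**
- What may go wrong: the addition may stop at an open-chain vinylogous Michael adduct, because ring closure must form a bond to a crowded, doubly oxygenated carbon while the pyran terminus carries a ring substituent. Protodesilylation of the diene by traces of moisture and oligomerisation of the ynone would have the same effect. A lesser deviation is aromatisation with loss of silanol in place of methanol, which would leave the C7 oxygen methylated.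
- Fallback: this one uses Friedel–Crafts chemistry and no cycloaddition. It cannot branch from a numbered intermediate of the diene line; it replaces compounds 1 to 11, sets out from commercial 1-(2,4-dihydroxyphenyl)ethanone F1 and comes back to the route at 12. F1 is C-prenylated with 2-methylbut-3-en-2-ol and BF3·OEt2 in 1,4-dioxane at the position para to the chelated hydroxyl, which is not flanked by two oxygens. This gives 1-[2,4-dihydroxy-5-(3-methylbut-2-en-1-yl)phenyl]ethanone F2, which is separated from any isomer alkylated between the oxygens. Formic acid at 60 °C then adds the only neighbouring hydroxyl across the prenyl alkene in the Markovnikov sense and closes the chroman 12. Linear fusion here depends on a separation of regioisomers, which is why this is the fallback and not the plan.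

**Step 3.**
- What may go wrong: ionisation of the tertiary C–O bond under the acid, followed by alkene formation or carbon–carbon cyclisation of the keto ester onto the cation; or dehydration toward the ring, giving the non-conjugated endocyclic enol ether.
- Fallback: it sets out from 3 and comes back at 7, bypassing 4, 5 and 6 and avoiding acid altogether. Methylenation of the lactone carbonyl with Cp2TiMe2 (PhMe, 65 °C) gives 2,2-dimethyl-6-methylideneoxane F3. Acylation of this enol ether with trichloroacetyl chloride and pyridine (CH2Cl2, 0 °C) gives (3E)-1,1,1-trichloro-3-(6,6-dimethyloxan-2-ylidene)propan-2-one F4. Haloform-type cleavage with K2CO3 in methanol converts the trichloromethyl ketone into the methyl ester 7.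

**Step 6.**
- What may go wrong: slow hydride abstraction, because the acetyl group withdraws electron density from the ring, leaving incomplete conversion; and competing oxidation or quinone addition at the free phenol.
- Fallback: it sets out from 12 and comes back at 13, replacing hydride abstraction by radical bromination and elimination. Acetylation (Ac2O, pyridine) gives 6-acetyl-2,2-dimethyl-3,4-dihydro-2H-chromen-7-yl acetate F5. Benzylic bromination with NBS and catalytic AIBN (PhCF3, 80 °C) gives 6-acetyl-4-bromo-2,2-dimethyl-3,4-dihydro-2H-chromen-7-yl acetate F6. Dehydrobromination with Et3N gives 6-acetyl-2,2-dimethyl-2H-chromen-7-yl acetate F7, and K2CO3 in methanol removes the acetate to give 13.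

**Step 9.**
- What may go wrong: sluggish acylation of the enolate by an electron-rich para-alkoxybenzoate, so that self-condensation of the ketone or reversal by methoxide competes.
- Fallback: it sets out from 17 (with 13 as partner) and comes back at 18, making the C–C bond intramolecularly by Baker–Venkataraman rearrangement. Saponification of 17 (LiOH, THF/H2O) gives 2,2-dimethyl-2H-chromene-6-carboxylic acid F8. Esterification of the phenol of 13 with F8 (EDC·HCl, DMAP, CH2Cl2), which avoids an acid chloride and its hydrogen chloride, gives 6-acetyl-2,2-dimethyl-2H-chromen-7-yl 2,2-dimethyl-2H-chromene-6-carboxylate F9. KOtBu in THF then generates the ketone enolate, which takes the aroyl group from oxygen to carbon and gives 18 after a buffered quench.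

## Further compounds

F1 | step 5 | 1-(2,4-dihydroxyphenyl)ethanone | CC(=O)c1ccc(O)cc1O
F2 | step 5 | 1-[2,4-dihydroxy-5-(3-methylbut-2-en-1-yl)phenyl]ethanone | CC(=O)c1cc(CC=C(C)C)c(O)cc1O
F3 | step 3 | 2,2-dimethyl-6-methylideneoxane | C=C1CCCC(C)(C)O1
F4 | step 3 | (3E)-1,1,1-trichloro-3-(6,6-dimethyloxan-2-ylidene)propan-2-one | ClC(Cl)(Cl)C(=O)/C=C1\CCCC(C)(C)O1
F5 | step 6 | 6-acetyl-2,2-dimethyl-3,4-dihydro-2H-chromen-7-yl acetate | CC(=O)Oc1cc2OC(C)(C)CCc2cc1C(C)=O
F6 | step 6 | 6-acetyl-4-bromo-2,2-dimethyl-3,4-dihydro-2H-chromen-7-yl acetate (racemic) | CC(=O)Oc1cc2OC(C)(C)CC(Br)c2cc1C(C)=O
F7 | step 6 | 6-acetyl-2,2-dimethyl-2H-chromen-7-yl acetate | CC(=O)Oc1cc2OC(C)(C)C=Cc2cc1C(C)=O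
F8 | step 9 | 2,2-dimethyl-2H-chromene-6-carboxylic acid | OC(=O)c1ccc2OC(C)(C)C=Cc2c1
F9 | step 9 | 6-acetyl-2,2-dimethyl-2H-chromen-7-yl 2,2-dimethyl-2H-chromene-6-carboxylate | CC(=O)c1cc2C=CC(C)(C)Oc2cc1OC(=O)c1ccc2OC(C)(C)C=Cc2c1
A1 | alternative 1 | 1-[4-hydroxy-5-[(Z)-3-hydroxy-3-methylbut-1-enyl]-2-(methoxymethoxy)phenyl]-3-[4-hydroxy-3-[(Z)-3-hydroxy-3-methylbut-1-enyl]phenyl]propane-1,3-dione | COCOc1cc(O)c(/C=C\C(C)(C)O)cc1C(=O)CC(=O)c1ccc(O)c(/C=C\C(C)(C)O)c1
A2 | alternative 1 | 1-[7-(methoxymethoxy)-2-oxo-2H-chromen-6-yl]-3-(2-oxo-2H-chromen-6-yl)propane-1,3-dione | COCOc1cc2OC(=O)C=Cc2cc1C(=O)CC(=O)c1ccc2OC(=O)C=Cc2c1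
A3 | alternative 2 | 1-(2,2-dimethyl-2H-chromen-6-yl)-3-(7-hydroxy-8-iodo-2,2-dimethyl-2H-chromen-6-yl)propane-1,3-dione | CC1(C)C=Cc2cc(C(=O)CC(=O)c3cc4C=CC(C)(C)Oc4c(I)c3O)ccc2O1
A4 | alternative 2 | 1-[2-hydroxy-3-iodo-4-(2-methylbut-3-yn-2-yloxy)phenyl]-3-[4-(2-methylbut-3-yn-2-yloxy)phenyl]propane-1,3-dione | C#CC(C)(C)Oc1ccc(cc1)C(=O)CC(=O)c1ccc(OC(C)(C)C#C)c(I)c1O
A5 | alternative 3 | methyl 2,2-dimethyl-2H-chromene-6-carboxylate | COC(=O)c1ccc2OC(C)(C)C=Cc2c1
A6 | alternative 3 | 2,2-dimethyl-2H,5H-pyrano[4,3-b]pyran-5-one | CC1(C)C=CC2=C(O1)C=COC2=O
A7 | alternative 3 | methyl propiolate | COC(=O)C#C
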